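**A stubborn count.** Divide the last product reading of a run by the free catalyst charged, and you get close to the same figure whichever charge you changed. Here are the flasks, the readings and the questions.

| flask | starting material | partner | free catalyst | time |
|---|---|---|---|---|
| Friday's | 0.600 M | 1.50 M | 0.00600 M |  |
| Thursday's | 0.600 M | 0.750 M | 0.00600 M |  |
| Wednesday's | 0.600 M | 1.50 M | 0.0180 M |  |
| Monday's | 1.20 M | 1.50 M | 0.00600 M |  |
| Sunday's | 0.120 M | 0.300 M | 0.00600 M | 81 min |

| run | time / min | [product] / M |
|---|---|---|
| Friday's run | 10 | 0.0492 |
| Friday's run | 20 | 0.0835 |
| Friday's run | 30 | 0.1040 |
| Friday's run | 40 | 0.1186 |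
| Friday's run | 51 | 0.1255 |
| Friday's run | 61 | 0.1328 |
| Friday's run | 71 | 0.1375 |
| Friday's run | 81 | 0.1373 |
| Thursday's run | 10 | 0.0442 |
| Thursday's run | 20 | 0.0681 |
| Thursday's run | 30 | 0.0903 |
| Thursday's run | 40 | 0.1050 |
| Thursday's run | 51 | 0.1139 |
| Thursday's run | 61 | 0.1190 |
| Thursday's run | 71 | 0.1262 |
| Thursday's run | 81 | 0.1262 |
| Wednesday's run | 10 | 0.1527 |
| Wednesday's run | 20 | 0.2396 |
| Wednesday's run | 30 | 0.2942 |
| Wednesday's run | 40 | 0.3287 |
| Wednesday's run | 51 | 0.3556 |
| Wednesday's run | 61 | 0.3752 |
| Wednesday's run | 71 | 0.3864 |
| Wednesday's run | 81 | 0.4014 |
| Monday's run | 10 | 0.0657 |
| Monday's run | 20 | 0.0999 |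
| Monday's run | 30 | 0.1195 |
| Monday's run | 40 | 0.1289 |
| Monday's run | 51 | 0.1347 |
| Monday's run | 61 | 0.1383 |
| Monday's run | 71 | 0.1368 |
| Monday's run | 81 | 0.1420 |

(readings scatter by 0.002 M)

1. the exponent of [free catalyst] in the starting rate at the charge of the Friday's run (at the point where two percent of the starting material have become product)
2. the exponent of [starting material] in the starting rate at the charge of the Friday's run (at the point where two percent of the starting material have become product) (one fixed amount of product, the same in the runs compared)
3. product in the Sunday's run at 81 min, as a share of the starting material charged

- Overall: starting material + partner -> product, with free catalyst as catalyst.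
- Constant volume, constant temperature.
- The analysis sees a species whether free or bound.
- An order is taken over about fifteen percent of the charge, up and down.

**Reading the count.** Friday's last reading is 0.1373 M of product, level with the one before it, with 0.463 M of starting material not turned to product, and that reads as a catalyst lost while it works. So define the turnover capacity, the turnover number of this catalyst: product made per unit of free catalyst charged before that catalyst is lost. Friday's run reads 22.9. Monday's run, with twice the starting material, reads 23.7. Wednesday's run, with 3.00 times the catalyst, reads 22.3. Thursday's run, with half the partner, reads 21.0.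

**The small correction.** If each unit of catalyst buys that many units of product, then at a given amount of product the live catalyst is the charge minus product divided by capacity. In Friday's run, two percent of the starting material is 0.0120 M of product, which costs 5.24 × 10⁻⁴ M of catalyst, or 8.74% of the charge. On that count the loss at this amount of product is the same for any catalyst charge, so the live catalyst is the charge minus a fixed amount. If the rate follows live catalyst directly, the exponent is the charge over the live catalyst, 1.10.

For Sunday's run, my reckoning gives a capacity of 0.137 M, more than the 0.120 M of starting material charged. The count therefore sets no ceiling below full conversion there, though the live catalyst falls as product forms.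

**The forecast.** Its ground is that “the catalyst dies per turnover”. It gives 1.08 for the catalyst exponent, a shade below my figure, and 0.45 for the starting material exponent. For Sunday's run it gives 59%, within 43% to 73%.

**The result.** The exponents come out at 1.1 and 0.40, both near the forecast. Sunday's run gives 66.4%, which is 7.4 percentage points above it.

    free catalyst + starting material → catalyst-substrate complex (9.780 L mol⁻¹ min⁻¹)
    catalyst-substrate complex + partner → product + free catalyst (2.418 L mol⁻¹ min⁻¹)
    2 starting material ⇌ idle substrate dimer, settled at all times (7.270 L mol⁻¹)
    free catalyst + starting material → spent catalyst + starting material (0.4158 L mol⁻¹ min⁻¹)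

**Sunday's catalyst.** Sunday's run made 0.0796 M of product, and by the count that used 58.1% of its capacity. The step from free catalyst + starting material to spent catalyst + starting material is the main reason that Sunday's run stands short of full conversion at 81 min, with 59% of what is missing: without it, Sunday's run reaches 86.3% instead of 66.4%. By the count, Wednesday's run at 0.0120 M of product has 3.19 times the live catalyst of Friday's run, and at that point the rate of Wednesday's run is 3.1 times that of Friday's run.

The readings were computed on assumed constants; noise was put on by code.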